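**Retrosynthetic overview**

1. Locants: coumarin O1–C8a as usual; cyclohexene ring C1' (bears the aroyl C=O), C2' (=CH), C5' (CHMe), C6' (CH carrying the 1-hydroxyethyl group, carbinol carbon C7').
2. Last disconnection: the C6 prenyl group and the free 7-OH both come from one 7-O-(1,1-dimethylallyl) ether by aromatic Claisen rearrangement; the same ether masks the phenol during the key step.
3. Key disconnection: ring bond C1'–C6', made by a PMe3-mediated intramolecular Morita–Baylis–Hillman-type epoxide opening of an acyclic (E)-aryl enone carrying a cis-(2R,3S)-oxirane at C6'/C7'. The enabling feature is the γ-hydroxy ketone (homo-aldol) array O=C–C1'–C6'–C7'(OH) set inside the conjugated C2'=C1'–C=O unit of the cyclohexene ring: C1' is a latent enone α-carbanion and the C7' hydroxyl is the oxygen of an oxirane opened at C6'.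
4. The enone comes from aldol condensation of an 8-acetylcoumarin (Pechmann, Friedel–Crafts acetylation, 5-O-methylation, 7-O-tert-allylation) with an epoxy aldehyde built from (S)-lactaldehyde silyl ether (anti-selective crotylboration, diol-to-epoxide conversion with retention, linear hydroformylation).
5. Order of ring formation: pyranone ring of the coumarin (step 1), oxirane ring (step 8, consumed later), cyclohexene ring (step 12).

Key step: step 12

Assumption: (2S)-2-[(tert-butyldimethylsilyl)oxy]propanal is taken as a catalogue compound (otherwise two routine steps from ethyl (S)-lactate: silylation, then DIBAL-H reduction).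

**Route**

Step 1
Reactants: 1 phloroglucinol (benzene-1,3,5-triol); 2 ethyl 2-methylacetoacetate (ethyl 2-methyl-3-oxobutanoate)
Product: 3 dihydroxycoumarin (5,7-dihydroxy-3,4-dimethyl-2H-chromen-2-one)
Conditions: conc. H2SO4, 0 °C → rt
Reagents that add atoms: none
Why: Pechmann condensation of the symmetrical, highly nucleophilic triol with the β-keto ester (transesterification, ring hydroxyalkylation, dehydration) should give the coumarin with the ketone methyl at C4 and the α-methyl at C3, and no stereocentre is formed.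

Step 2
Reactants: 3 dihydroxycoumarin
Product: 4 acetyl diol (8-acetyl-5,7-dihydroxy-3,4-dimethyl-2H-chromen-2-one)
Conditions: AcCl (1.1 equiv), AlCl3 (4 equiv), PhNO2, 75 °C; aq. HCl work-up
Reagents that add atoms: acetyl chloride CC(=O)Cl
Why: Friedel–Crafts acylation of the phloroglucinol-type ring is expected at C8, the usual site of C-acylation in 5,7-dihydroxycoumarins, and the aluminium-chelated ortho-hydroxy ketone so formed is deactivated toward a second acylation.

Step 3
Reactants: 4 acetyl diol
Product: 5 methyl ether (8-acetyl-7-hydroxy-5-methoxy-3,4-dimethyl-2H-chromen-2-one)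
Conditions: MeI (1.05 equiv), K2CO3 (1.1 equiv), acetone, rt
Reagents that add atoms: iodomethane CI
Why: Williamson etherification with one equivalent of base should select the free 5-hydroxyl, which is para to the acetyl group, over the 7-hydroxyl, which is held in a six-membered hydrogen bond to the C8 carbonyl (the selectivity of 2,4-dihydroxyacetophenones).

Step 4
Reactants: 5 methyl ether
Product: 6 propargyl ether (8-acetyl-5-methoxy-3,4-dimethyl-7-[(2-methylbut-3-yn-2-yl)oxy]-2H-chromen-2-one)
Conditions: 3-chloro-3-methylbut-1-yne, DBU, CuCl2·2H2O (cat.), MeCN, 0 °C → rt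
Reagents that add atoms: 3-chloro-3-methylbut-1-yne CC(C)(Cl)C#C
Why: Copper-catalysed propargylic etherification, in which the amidine base fully deprotonates the acidic hydrogen-bonded phenol and the phenoxide attacks the tertiary carbon of a copper-activated propargyl electrophile, should give the tertiary ether without forming a stereocentre.

Step 5
Reactants: 6 propargyl ether
Product: 7 aryl methyl ketone (8-acetyl-5-methoxy-3,4-dimethyl-7-[(2-methylbut-3-en-2-yl)oxy]-2H-chromen-2-one)
Conditions: H2 (1 atm), Pd/CaCO3 poisoned with Pb(OAc)2, quinoline, EtOAc, rt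
Reagents that add atoms: none
Why: Semi-hydrogenation over lead-poisoned palladium should reduce the terminal alkyne to the alkene and stop there, leaving the tetrasubstituted coumarin C3=C4 bond and the aryl ketone untouched.

Step 6
Reactants: 8 silyloxy aldehyde ((2S)-2-[(tert-butyldimethylsilyl)oxy]propanal)
Product: 10 homoallylic alcohol ((2S,3R,4R)-2-[(tert-butyldimethylsilyl)oxy]-4-methylhex-5-en-3-ol), via pinacol borate ester 9 (not isolated)
Conditions: (E)-crotylboronic acid pinacol ester, (R)-TRIP [(R)-3,3'-bis(2,4,6-triisopropylphenyl)-1,1'-binaphthyl-2,2'-diyl hydrogen phosphate] (5 mol %), 4 Å MS, PhMe, −30 °C; then aq. NaHCO3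
Reagents that add atoms: (E)-crotylboronic acid pinacol ester C/C=C/CB1OC(C)(C)C(C)(C)O1
Why: Chiral-phosphoric-acid-catalysed crotylboration through a closed chair (Zimmerman–Traxler) transition state, in which the (E)-crotyl geometry sets the anti relationship of the new C3 hydroxyl and C4 methyl centres, while the 2,3-anti relationship follows from polar Felkin–Anh addition anti to the silyloxy group on the re face, the face the (R)-catalyst is chosen to favour as well (matched pair).

Step 7
Reactants: 10 homoallylic alcohol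
Product: 11 diol ((2S,3R,4R)-4-methylhex-5-ene-2,3-diol)
Conditions: p-TsOH·H2O (cat.), MeOH, rt
Reagents that add atoms: none
Why: Acid-catalysed methanolysis of the secondary silyl ether (protecting-group removal) should free the anti-1,2-diol without touching the stereocentres or the terminal alkene.

Step 8
Reactants: 11 diol
Product: 14 epoxy alkene ((2R,3S)-2-[(2R)-but-3-en-2-yl]-3-methyloxirane), via cyclic orthoacetate 12 (not isolated), via bromo acetate 13 (not isolated)
Conditions: MeC(OMe)3, PPTS (cat.), CH2Cl2, rt; then AcBr, CH2Cl2, 0 °C; then K2CO3, MeOH, rt (14 kept as a solution because of its volatility)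
Reagents that add atoms: none
Why: One-pot diol-to-epoxide conversion through a cyclic orthoester, in which opening of the acetoxonium ion by bromide and ring closure by the liberated alkoxide each invert the same carbon, so that both C–O configurations of the anti-diol are retained and the cis-epoxide results whichever carbon takes the bromide.

Step 9
Reactants: 14 epoxy alkene
Product: 15 epoxy aldehyde ((4R)-4-[(2R,3S)-3-methyloxiran-2-yl]pentanal)
Conditions: Rh(acac)(CO)2 (1 mol %), Xantphos (2 mol %), CO/H2 (1:1, 10 bar), PhMe, 60 °C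
Reagents that add atoms: carbon monoxide [C-]#[O+]
Why: Rhodium-catalysed hydroformylation with a wide-bite-angle diphosphine should place the formyl group on the terminal carbon of the α-branched monosubstituted alkene (linear selectivity) under neutral conditions that the epoxide tolerates, and no stereocentre is formed or touched.

Step 10
Reactants: 7 aryl methyl ketone; 15 epoxy aldehyde
Product: 17 aldol adduct (8-[(6R)-3-hydroxy-6-[(2R,3S)-3-methyloxiran-2-yl]heptanoyl]-5-methoxy-3,4-dimethyl-7-[(2-methylbut-3-en-2-yl)oxy]-2H-chromen-2-one as a mixture of C3 epimers), via lithium enolate 16 (not isolated)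
Conditions: LiN(SiMe3)2 (1.05 equiv), THF, −78 °C; then 15, −78 °C; aq. NH4Cl at −78 °C
Reagents that add atoms: none
Why: Directed aldol addition, in which kinetic deprotonation of the acetyl methyl group by the hindered amide base gives the lithium enolate that adds to the aldehyde faster than it opens the epoxide, forms the new carbinol centre without control, which is acceptable because step 11 removes it.

Step 11
Reactants: 17 aldol adduct
Product: 19 enone epoxide (8-[(2E,6R)-6-[(2R,3S)-3-methyloxiran-2-yl]hept-2-enoyl]-5-methoxy-3,4-dimethyl-7-[(2-methylbut-3-en-2-yl)oxy]-2H-chromen-2-one), via mesylate 18 (not isolated)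
Conditions: MsCl, Et3N, CH2Cl2, 0 °C; then DBU, rt
Reagents that add atoms: none
Why: Mesylation and base-induced E1cB elimination of the β-mesyloxy ketone should give the conjugated enone in its thermodynamically preferred (E) geometry, a geometry that step 12 erases anyway, while the three epoxide-side stereocentres are untouched.

Step 12
Reactants: 19 enone epoxide
Product: 22 cyclohexenyl ketone (8-{[(5R,6R)-6-[(1S)-1-hydroxyethyl]-5-methylcyclohex-1-en-1-yl]carbonyl}-5-methoxy-3,4-dimethyl-7-[(2-methylbut-3-en-2-yl)oxy]-2H-chromen-2-one), via phosphonium enolate 20 (not isolated), via phosphonium alkoxide 21 (not isolated)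
Conditions: PMe3 (1.2 equiv), t-BuOH/THF, rt, Ar
Reagents that add atoms: none
Why: PMe3 adds reversibly to the enone β-carbon C2' to give phosphonium enolate 20, whose α-carbon C1' attacks oxirane carbon C6' from the side opposite its C–O bond while tert-butanol activates the epoxide by hydrogen bonding and protonates the alkoxide of 21, after which E1cB loss of PMe3 restores the C1'=C2' double bond. The closest known reaction type is the phosphine-mediated intramolecular Morita–Baylis–Hillman-type cyclisation of enones onto tethered epoxides (homologous aldol products). The cyclohexene ring closes in the 6-exo-tet mode, the breaking oxirane C–O bond lying outside the new ring. The C6' stereocentre is set by stereospecific inversion at the (2R)-oxirane carbon, which places the 1-hydroxyethyl group cis to the C5' methyl group fixed in step 6, whereas the carbinol centre C7' is the untouched (3S)-oxirane carbon and C5' is a spectator. The step needs exo rather than 7-endo opening, which the shorter six-membered transition state with collinear backside attack should secure, and it needs the phosphine to choose the acyclic enone over the tetrasubstituted coumarin C3=C4 bond and over direct epoxide opening, which the unhindered β-CH of the enone and the α-branched cis-disubstituted oxirane should secure. The ether on O7 prevents oxa-Michael closure to a chromanone, and the transient centres at C1' and C2' vanish on elimination, so no further diastereomer question arises.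

Step 13
Reactants: 22 cyclohexenyl ketone
Product: 24 target (7-hydroxy-8-{[(5R,6R)-6-[(1S)-1-hydroxyethyl]-5-methylcyclohex-1-en-1-yl]carbonyl}-5-methoxy-3,4-dimethyl-6-(3-methylbut-2-en-1-yl)-2H-chromen-2-one), via cyclohexadienone 23 (not isolated)
Conditions: PhMe (degassed), 120 °C, sealed tube
Reagents that add atoms: none
Why: Aromatic Claisen rearrangement ([3,3]-sigmatropic shift) of the 1,1-dimethylallyl aryl ether should deliver the allyl unit with allylic transposition to C6, the only ortho position bearing hydrogen since C8 is acylated, and tautomerisation of dienone 23 frees the hydrogen-bonded 7-hydroxyl, so the prenyl group is installed and the phenol unmasked without any reagent while the three remote stereocentres stay untouched.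

**Compound list**

1 | phloroglucinol (benzene-1,3,5-triol) | Oc1cc(O)cc(O)c1 | starting material
2 | ethyl 2-methylacetoacetate (ethyl 2-methyl-3-oxobutanoate) | CCOC(=O)C(C)C(C)=O | starting material
3 | 5,7-dihydroxy-3,4-dimethyl-2H-chromen-2-one | Cc1c(C)c2c(O)cc(O)cc2oc1=O | intermediate
4 | 8-acetyl-5,7-dihydroxy-3,4-dimethyl-2H-chromen-2-one | CC(=O)c1c(O)cc(O)c2c(C)c(C)c(=O)oc12 | intermediate
5 | 8-acetyl-7-hydroxy-5-methoxy-3,4-dimethyl-2H-chromen-2-one | COc1cc(O)c(C(C)=O)c2oc(=O)c(C)c(C)c12 | intermediate
6 | 8-acetyl-5-methoxy-3,4-dimethyl-7-[(2-methylbut-3-yn-2-yl)oxy]-2H-chromen-2-one | COc1cc(OC(C)(C)C#C)c(C(C)=O)c2oc(=O)c(C)c(C)c12 | intermediate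
7 | 8-acetyl-5-methoxy-3,4-dimethyl-7-[(2-methylbut-3-en-2-yl)oxy]-2H-chromen-2-one | COc1cc(OC(C)(C)C=C)c(C(C)=O)c2oc(=O)c(C)c(C)c12 | intermediate
8 | (2S)-2-[(tert-butyldimethylsilyl)oxy]propanal | C[C@H](O[Si](C)(C)C(C)(C)C)C=O | starting material
9 | pinacol borate ester of 10: 2-{[(2S,3R,4R)-2-[(tert-butyldimethylsilyl)oxy]-4-methylhex-5-en-3-yl]oxy}-4,4,5,5-tetramethyl-1,3,2-dioxaborolane | C[C@H](O[Si](C)(C)C(C)(C)C)[C@H](OB1OC(C)(C)C(C)(C)O1)[C@H](C)C=C | intermediate
10 | (2S,3R,4R)-2-[(tert-butyldimethylsilyl)oxy]-4-methylhex-5-en-3-ol | C[C@H](O[Si](C)(C)C(C)(C)C)[C@H](O)[C@H](C)C=C | intermediate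
11 | (2S,3R,4R)-4-methylhex-5-ene-2,3-diol | C[C@H](O)[C@H](O)[C@H](C)C=C | intermediate
12 | cyclic orthoacetate: (4S,5R)-5-[(2R)-but-3-en-2-yl]-2-methoxy-2,4-dimethyl-1,3-dioxolane (C2 epimers) | C[C@@H]1OC(C)(OC)O[C@@H]1[C@H](C)C=C | intermediate
13 | bromo acetate: (2R,3R,4R)-2-bromo-4-methylhex-5-en-3-yl acetate | C[C@@H](Br)[C@H](OC(C)=O)[C@H](C)C=C | intermediate
14 | (2R,3S)-2-[(2R)-but-3-en-2-yl]-3-methyloxirane | C[C@@H]1O[C@@H]1[C@H](C)C=C | intermediate
15 | (4R)-4-[(2R,3S)-3-methyloxiran-2-yl]pentanal | C[C@@H]1O[C@@H]1[C@H](C)CCC=O | intermediate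
16 | lithium enolate of 7: lithium 1-{5-methoxy-3,4-dimethyl-7-[(2-methylbut-3-en-2-yl)oxy]-2-oxo-2H-chromen-8-yl}ethen-1-olate | [Li+].C=C([O-])c1c(OC(C)(C)C=C)cc(OC)c2c(C)c(C)c(=O)oc12 | intermediate
17 | 8-[(6R)-3-hydroxy-6-[(2R,3S)-3-methyloxiran-2-yl]heptanoyl]-5-methoxy-3,4-dimethyl-7-[(2-methylbut-3-en-2-yl)oxy]-2H-chromen-2-one (C3 epimers) | C[C@@H]1O[C@@H]1[C@H](C)CCC(O)CC(=O)c2c(OC(C)(C)C=C)cc(OC)c3c(C)c(C)c(=O)oc23 | intermediate
18 | 3-O-methanesulfonate of 17 | C[C@@H]1O[C@@H]1[C@H](C)CCC(OS(C)(=O)=O)CC(=O)c2c(OC(C)(C)C=C)cc(OC)c3c(C)c(C)c(=O)oc23 | intermediate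
19 | 8-[(2E,6R)-6-[(2R,3S)-3-methyloxiran-2-yl]hept-2-enoyl]-5-methoxy-3,4-dimethyl-7-[(2-methylbut-3-en-2-yl)oxy]-2H-chromen-2-one | C[C@@H]1O[C@@H]1[C@H](C)CC/C=C/C(=O)c2c(OC(C)(C)C=C)cc(OC)c3c(C)c(C)c(=O)oc23 | intermediate
20 | zwitterionic phosphonium enolate: PMe3 adduct at C3 of the heptenoyl chain of 19 (C3 epimers) | C[C@@H]1O[C@@H]1[C@H](C)CCC([P+](C)(C)C)C=C([O-])c2c(OC(C)(C)C=C)cc(OC)c3c(C)c(C)c(=O)oc23 | intermediate
21 | cyclised phosphonium alkoxide: 2-(trimethylphosphonio)cyclohexyl aryl ketone bearing the (1S)-1-oxidoethyl group (C1', C2' epimers) | COc1cc(OC(C)(C)C=C)c(C(=O)C2C([P+](C)(C)C)CC[C@@H](C)[C@H]2[C@H](C)[O-])c2oc(=O)c(C)c(C)c12 | intermediate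
22 | 8-{[(5R,6R)-6-[(1S)-1-hydroxyethyl]-5-methylcyclohex-1-en-1-yl]carbonyl}-5-methoxy-3,4-dimethyl-7-[(2-methylbut-3-en-2-yl)oxy]-2H-chromen-2-one | COc1cc(OC(C)(C)C=C)c(C(=O)C2=CCC[C@@H](C)[C@H]2[C@H](C)O)c2oc(=O)c(C)c(C)c12 | intermediate
23 | ortho-dienone: 8-{[(5R,6R)-6-[(1S)-1-hydroxyethyl]-5-methylcyclohex-1-en-1-yl]carbonyl}-5-methoxy-3,4-dimethyl-6-(3-methylbut-2-en-1-yl)-2H-chromene-2,7(6H)-dione (C6 epimers) | COC1=C2C(C)=C(C)C(=O)OC2=C(C(=O)C3=CCC[C@@H](C)[C@H]3[C@H](C)O)C(=O)C1CC=C(C)C | intermediate
24 | 7-hydroxy-8-{[(5R,6R)-6-[(1S)-1-hydroxyethyl]-5-methylcyclohex-1-en-1-yl]carbonyl}-5-methoxy-3,4-dimethyl-6-(3-methylbut-2-en-1-yl)-2H-chromen-2-one | COc1c(CC=C(C)C)c(O)c(C(=O)C2=CCC[C@@H](C)[C@H]2[C@H](C)O)c2oc(=O)c(C)c(C)c12 | target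

**Step count and risks**

Total step count: 13. Longest linear sequence: 9 steps (steps 1–5, then 10–13); the aldehyde branch (steps 6–9) joins at step 10.

Steps most likely to fail:

1. Step 12. The 6-exo opening at the α-branched oxirane carbon may be slow, so that the phosphonium enolate is diverted into intermolecular Rauhut–Currier-type dimerisation or the phosphine opens the epoxide directly. The fallback sets out from 19 and returns at 22, replacing the phosphine trigger by a reductively generated ketone enolate. Conjugate reduction of the enone with [(Ph3P)CuH]6 (PhMe, rt) should give the saturated epoxy ketone F1. KOt-Bu in t-BuOH/THF should then effect intramolecular enolate alkylation by 6-exo-tet epoxide opening, with the same inversion at C6', to give the cyclohexyl ketone F2. Silylation (TMSOTf, Et3N, CH2Cl2) gives the bis(trimethylsilyl) derivative F3, and Saegusa–Ito dehydrogenation with Pd(OAc)2 in MeCN followed by mild acidic work-up should reinstall the C1'=C2' double bond, β-hydride loss being expected from the less hindered C2' methylene.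

2. Step 4. O-alkylation of the hydrogen-bonded, weakly nucleophilic 7-phenoxide may be sluggish and lose out to elimination of the tertiary chloride to the enyne. The fallback sets out from 5 and returns at 7, making step 5 unnecessary. It is a Tsuji–Trost-type O-allylation with zerovalent palladium (Pd(PPh3)4, THF, 0 °C) and tert-butyl 2-methylbut-3-en-2-yl carbonate F4, itself made from 2-methylbut-3-en-2-ol with n-BuLi and Boc2O. The phenoxide should attack the more substituted terminus of the π-(1,1-dimethylallyl)palladium complex.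

3. Step 10. The base may deprotonate the vinylogously acidic C4 methyl group of the coumarin instead of the acetyl group, or the lithium aldolate may attack the epoxide on warming. The fallback sets out from 7 and returns at 19, bypassing 16–18 and step 11 by a Wittig olefination. Soft enolisation (TMSOTf, Et3N, CH2Cl2, 0 °C) gives the silyl enol ether F5, and NBS (THF, 0 °C) gives the bromomethyl ketone F6. PPh3 (PhMe, rt) gives the phosphonium bromide F7, and aqueous NaOH gives the stabilised ylide F8. F8 should condense with aldehyde 15 (CH2Cl2, 40 °C) to give the (E)-enone under neutral conditions.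

Further compounds
F1 | step 12 | saturated epoxy ketone: 8-[(6R)-6-[(2R,3S)-3-methyloxiran-2-yl]heptanoyl]-5-methoxy-3,4-dimethyl-7-[(2-methylbut-3-en-2-yl)oxy]-2H-chromen-2-one | C[C@@H]1O[C@@H]1[C@H](C)CCCCC(=O)c2c(OC(C)(C)C=C)cc(OC)c3c(C)c(C)c(=O)oc23
F2 | step 12 | cyclohexyl ketone: 8-{[(2R,3R)-2-[(1S)-1-hydroxyethyl]-3-methylcyclohexyl]carbonyl}-5-methoxy-3,4-dimethyl-7-[(2-methylbut-3-en-2-yl)oxy]-2H-chromen-2-one (C1 epimers) | COc1cc(OC(C)(C)C=C)c(C(=O)C2CCC[C@@H](C)[C@H]2[C@H](C)O)c2oc(=O)c(C)c(C)c12
F3 | step 12 | bis(trimethylsilyl) derivative of F2 (trimethylsilyl enol ether of the ketone, trimethylsilyl ether of the alcohol) | COc1cc(OC(C)(C)C=C)c(C(O[Si](C)(C)C)=C2CCC[C@@H](C)[C@H]2[C@H](C)O[Si](C)(C)C)c2oc(=O)c(C)c(C)c12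
F4 | step 4 | tert-butyl 2-methylbut-3-en-2-yl carbonate | C=CC(C)(C)OC(=O)OC(C)(C)C
F5 | step 10 | trimethylsilyl enol ether of 7 | C=C(O[Si](C)(C)C)c1c(OC(C)(C)C=C)cc(OC)c2c(C)c(C)c(=O)oc12
F6 | step 10 | 8-(bromoacetyl)-5-methoxy-3,4-dimethyl-7-[(2-methylbut-3-en-2-yl)oxy]-2H-chromen-2-one | BrCC(=O)c1c(OC(C)(C)C=C)cc(OC)c2c(C)c(C)c(=O)oc12
F7 | step 10 | (2-aryl-2-oxoethyl)triphenylphosphonium bromide derived from F6 | [Br-].O=C(C[P+](c1ccccc1)(c1ccccc1)c1ccccc1)c1c(OC(C)(C)C=C)cc(OC)c2c(C)c(C)c(=O)oc12
F8 | step 10 | stabilised ylide: 8-[(triphenyl-λ5-phosphanylidene)acetyl]-5-methoxy-3,4-dimethyl-7-[(2-methylbut-3-en-2-yl)oxy]-2H-chromen-2-one | O=C(C=P(c1ccccc1)(c1ccccc1)c1ccccc1)c1c(OC(C)(C)C=C)cc(OC)c2c(C)c(C)c(=O)oc12
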